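## Structural features

2,3,7-Tribromoindole is a planar bicyclic heteroarene in which a pyrrole ring (N1, C2, C3, C3a, C7a) is fused to a benzene ring (C3a, C4–C7, C7a) through the shared C3a–C7a bond. It has no stereocentre, so no stereocentres stand next to each other and none has to be set or protected. Bromine sits on both carbons of the pyrrole ring (C2 and C3) and on C7, the benzene carbon next to the ring-fusion carbon C7a that carries N1; N1 itself is unsubstituted. The 2,3-dibromo-1H-indole unit is the fragile part: it is sensitive to acid, light and moisture, because its 3H-indole tautomer hydrolyses towards oxindoles. The C7 aryl bromide, once in place, tolerates neither alkyllithium reagents nor hydrogenolysis. The real difficulty is the C7 bromine, since electrophilic bromination of an indole goes to C3, C2 and then C5/C6, and that of an indoline goes to C5, so C7 has to be fixed by the way the ring system is assembled. The feature exploited is the ortho relationship of N1 on C7a and bromine on C7, which is the pattern left when a nitrogen nucleophile and an electrophile add to the two carbons of an aryne; C2 and C3 serve as the two-carbon tether that delivers nitrogen to C7a.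

## Logic of the disconnections

C2–Br and C3–Br: 13 is taken back to 10 and two equivalents of 11. These bonds are cut first because C3 and C2 are the positions at which the pyrrole ring reacts with electrophiles of its own accord, and because the 2,3-dibromo unit is the least durable part of 13 and should exist only at the end. The cut removes two of the three halogens and leaves a stable intermediate. The forward step must stop after exactly two brominations, pass through 12 (C3 first), spare C4–C6 and exclude water.

C2=C3 unsaturation: 10 is taken back to 9. The double bond is given up so that C2 and C3 become a saturated two-carbon chain, which the ring-forming step can use as a tether. No skeletal bond is cut, but the change in oxidation level opens the way to the next disconnection. The forward step needs an oxidant that dehydrogenates the five-membered ring without touching C7–Br, and it must precede the use of 11, because the nitrogen of 9 would send an electrophile to C5.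

N1–Si: 9 is taken back to 8. This only restores the silyl group that the ring-forming step requires on nitrogen. In the forward direction the bond is weak enough to be cleaved in the work-up, so no separate operation is spent on it.

C7–Br and N1–C7a: 8 is taken back through 7, 6 and 5 to 3 and 4. The two bonds lie on neighbouring benzene carbons; cutting both opens the five-membered ring and exposes 6, which has a formal triple bond between the future C7a and C7, a nitrogen nucleophile on the tether, and 4 as the electrophile. The gain is the largest of the route: a bicyclic, regiodefined bromoarene becomes a monocyclic fluoroarene with one side chain. The forward step demands a single regioisomer of 6 (hence 5, metalated next to fluorine), attack of nitrogen at the inner carbon, and a carbanion 7 that lasts until 4 is added. Nitrogen must therefore carry a group other than hydrogen that neither migrates nor blocks the addition.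

N–Si: 3 is taken back to 1 and 2. One bond is cut, and both fragments are commercial. The forward step must stop at the monosilylated stage and must avoid water.

## Other disconnections considered

Alternative 1: The cut is the C7–C7a bond, so that the benzene ring is grown onto a pyrrole that already carries the C3 bromine. The precursor would be tert-butyl 3-bromo-4-[(1Z)-4,4-dibromobuta-1,3-dien-1-yl]-1H-pyrrole-1-carboxylate A1. In the forward key step, irradiation of A1 at 365 nm over K2CO3 would close the triene formed by the pyrrole C=C bond and the dibromodiene in a 6π electrocyclisation. Base-assisted dehydrobromination of the resulting dihydroarene would give tert-butyl 3,7-dibromo-1H-indole-1-carboxylate A2.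
- In its favour: the C7 bromine of A2 is one of the two geminal bromines of A1 and cannot end up elsewhere, so on regiocontrol at C7 this plan is the equal of the chosen one. The C3 bromine travels in with the pyrrole and blocks closure towards the other β-carbon. A2 is already an indole, so no dehydrogenation is needed. No organolithium reagent or low temperature is involved, which makes this plan the better one in mildness and functional-group tolerance.
- Against it here: A1 is a 3,4-disubstituted pyrrole with a sensitive side chain and would itself take several steps (β-functionalisation of a protected pyrrole, chain extension to an enal, dibromo-olefination). Carbon–bromine bonds may be cleaved by the light, and a photochemical step is awkward to enlarge. After A2 the carbamate still has to be removed (which leads to 12) and C2 brominated.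
- Comparison: structurally both plans fix C7 by construction, one by building the benzene ring and the other by adding across it. Mechanistically a pericyclic closure stands against a polar addition, each a well-understood elementary process. In step economy the chosen plan is clearly shorter: it passes 12 in its fourth step from a commercial amine, whereas this plan would need roughly twice as many operations.

Alternative 2: Three bonds are cut at once, C3a–C7a, C4–C5 and C6–C7, which takes both rings apart. This leads to the ynamide diyne N-(but-3-yn-1-yl)-4-methyl-N-[(trimethylsilyl)ethynyl]benzenesulfonamide A3 and acetylene A4. In the forward key step RhCl(PPh3)3 would couple the two tethered alkynes of A3 to a rhodacyclopentadiene, A4 would insert, and reductive elimination would complete a [2+2+2] cycloaddition to 1-(4-methylbenzenesulfonyl)-7-(trimethylsilyl)indoline A5.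
- In its favour: it is the most convergent of the four plans, forming both rings and three carbon–carbon bonds in one catalytic, neutral step; here it is better than the chosen plan in bond-forming efficiency and mildness. The tether of A3 forces the silyl-bearing carbon to become C7 of A5, so its regiocontrol is the equal of the aryne route. C5 and C6 come from A4, the simplest two-carbon unit.
- Against it here: C7 arrives in A5 as silicon and not as bromine, so an ipso-bromodesilylation of A5 to 7-bromo-1-(4-methylbenzenesulfonyl)indoline A6 has to follow. The sulfonamide of A6 must then be cleaved next to an aryl bromide, where electron-transfer methods threaten the C–Br bond, before the route could join at 9. A3 needs its own sequence (sulfonamide formation and N-alkynylation). The gaseous A4 has to compete with self-oligomerisation of the terminal alkyne of A3.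
- Comparison: both plans build the five-membered ring and define C7 in one step. The aryne route puts bromine on C7 directly and sheds its nitrogen substituent in the work-up, while this plan needs two further steps from A5 through A6 to reach 9 and shares the dehydrogenation and dibromination after that. In step economy the chosen plan should be ahead by about three steps. The cycloaddition would be the more attractive only if analogues with other groups on the benzene ring were wanted.

Alternative 3: The cut is the C3–C3a bond, so that the five-membered ring is closed onto an aniline that already carries the C7 bromine. Conjugate addition of 2-bromoaniline A7 to ethyl propiolate A8 would give the precursor, ethyl (2Z)-3-[(2-bromophenyl)amino]prop-2-enoate A9, in one step. In the forward key step, constant-current electrolysis with KI in an undivided cell (carbon anode, platinum cathode) would oxidise iodide to an iodinating species that activates the enamine of A9 at the carbon α to the ester. Attack of the free ortho carbon on this position, rearomatisation and regeneration of iodide, with hydrogen evolution at the cathode, would give ethyl 7-bromo-1H-indole-3-carboxylate A10.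
- In its favour: the bromine is bought with A7 and only one ortho carbon is free, so the regiochemistry is as secure as in the chosen plan (equal). The indole oxidation level is reached directly, without a dehydrogenation (better). No pyrophoric base, low temperature or protecting group is involved and the oxidant is electric current (better in operational safety). The length is the equal of the chosen plan, four steps, if saponification of A10 to 7-bromo-1H-indole-3-carboxylic acid A11 is followed by two equivalents of 11, which would replace the carboxyl group at C3 of A11 by bromine (ipso-bromodecarboxylation) and brominate C2.
- Against it here: the ester carbon of A8 is introduced only to be expelled again. Enamines such as A9, without a substituent at the future C2, are more easily hydrolysed and less well tried in this oxidative closure than their substituted relatives. The bromine makes the arene less nucleophilic and may be reduced at the cathode of an undivided cell. The last operation asks for a bromodecarboxylation and a C2 bromination on the same sensitive nucleus.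
- Comparison: structurally this plan keeps the benzene ring intact and forms only a C–C bond, where the aryne route forms N1–C7a and C7–Br itself. Mechanistically a mediated anodic oxidation stands against a polar organolithium cascade whose regiochemistry follows from the position of fluorine. In step economy the two are level. The aryne route is retained because each of its bonds is formed in a stoichiometric polar event of predictable course, whereas the electrolysis would first have to be shown to tolerate the unsubstituted, bromine-bearing enamine A9. If cryogenic organolithium chemistry had to be avoided, this alternative would be the first choice.

Key step: step 2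

Remark on the chemistry: indole numbering is used for all intermediates (the fluorine-bearing carbon of 3 becomes C7a and its C–H neighbour becomes C7); 3 keeps the bulky tert-butyldimethylsilyl group on nitrogen and is used without chromatography because its N–Si bond hydrolyses readily; it is assumed that this bond in 8 is cleaved completely in the acidic work-up of step 2, so that 8 is not isolated.

## Route

Step 1
Reactants: 1 2-(2-fluorophenyl)ethanamine; 2 tert-butyldimethylsilyl chloride
Product: 3 N-(tert-butyldimethylsilyl)-2-(2-fluorophenyl)ethanamine
Conditions: Et3N (1.5 equiv), CH2Cl2, 0 °C to rt; evaporation, pentane, filtration under argon, used without chromatography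
Reagents that add atoms: tert-butyldimethylsilyl chloride, CC(C)(C)[Si](C)(C)Cl
Why: Nucleophilic substitution at silicon (N-silylation of a primary amine) with Et3N as acceptor for HCl; the bulk of the silyl group should stop the reaction at the monosilylated amine, and the non-aqueous isolation avoids hydrolysis of the N–Si bond.

Step 2
Reactants: 3 N-(tert-butyldimethylsilyl)-2-(2-fluorophenyl)ethanamine; 4 1,2-dibromotetrachloroethane
Product: 9 7-bromoindoline, via dilithio amide 5 (not isolated), via aryne amide 6 (not isolated), via 7-lithio-1-silylindoline 7 (not isolated), via 7-bromo-1-silylindoline 8 (not isolated)
Conditions: t-BuLi (2.2 equiv), THF, –78 to –40 °C; then 4 (1.3 equiv), –78 to 0 °C; then 1 M HCl, MeOH, rt; NaHCO3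
Reagents that add atoms: 1,2-dibromotetrachloroethane, BrC(Cl)(Cl)C(Cl)(Cl)Br
Why: t-BuLi first removes the N–H proton and then lithiates the only ring carbon that flanks fluorine, giving 5; on warming to about –40 °C 5 loses LiF, so the aryne 6 can lie only between the former C–F carbon (future C7a) and its lithiated neighbour (future C7). Ring closure follows as the silylamide nitrogen on the side chain attacks the aryne carbon closest to it, a 5-exo-dig process that creates N1–C7a and the five-membered ring; attack at the outer carbon would need an impossibly strained bridged ring, so the negative charge ends on C7 as aryllithium 7. Because nitrogen carries silicon and no proton, 7 is not quenched internally, and after recooling to –78 °C it takes a bromine atom from 4 (with loss of tetrachloroethene and LiBr) to give 8. Acidic methanolysis during work-up cleaves the labile N–Si bond and releases 9. The closest known reaction types are the aryne cyclisation of 2-(halophenyl)ethylamines to indolines, the addition of lithium amides to arynes followed by electrophilic capture of the ortho-aminoaryl metal, and the trapping of aryllithiums formed by anionic aryne cyclisation. No stereocentre is formed. The step needs one aryne regioisomer (secured by fluorine ortho to the tether, with a single free neighbouring C–H), nitrogen attack at the inner carbon (secured by tether length) and ring closure in preference to intermolecular addition of t-BuLi or of 7 to 6 (secured by dilution, the small excess of base and the high effective molarity of the tethered amide); the bulky silyl group and the low trapping temperature are meant to hold back N-to-C7 silyl migration in 7.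

Step 3
Reactants: 9 7-bromoindoline
Product: 10 7-bromo-1H-indole
Conditions: activated MnO2 (10 equiv), CH2Cl2, rt to reflux; filtration through Celite
Reagents that add atoms: none
Why: Heterogeneous dehydrogenation of an indoline by activated MnO2, driven by formation of the aromatic pyrrole ring; the aryl bromide is inert to this oxidant, and the step is placed before the bromination because the aniline-type nitrogen of 9 would direct an electrophile to C5.

Step 4
Reactants: 10 7-bromo-1H-indole; 11 N-bromosuccinimide
Product: 13 2,3,7-tribromo-1H-indole, via 3,7-dibromoindole 12 (not isolated)
Conditions: NBS (2.05 equiv), dry THF, –78 °C to rt, dark; aq. Na2S2O3/NaHCO3; Et3N-deactivated silica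
Reagents that add atoms: N-bromosuccinimide, O=C1CCC(=O)N1Br
Why: Electrophilic aromatic substitution of the indole by NBS: the first equivalent brominates C3, the most nucleophilic position, to give 12, and the second brominates C2 (directly or through a 3,3-dibromo-3H-indole that rearranges). The bromine at C7 deactivates the benzene ring, and exact stoichiometry, low temperature and exclusion of water and light should prevent a third bromination and hydrolysis towards oxindoles.

## Compound list

1 | 2-(2-fluorophenyl)ethanamine | NCCc1ccccc1F | starting material
2 | tert-butyldimethylsilyl chloride | CC(C)(C)[Si](C)(C)Cl | starting material
3 | N-(tert-butyldimethylsilyl)-2-(2-fluorophenyl)ethanamine | CC(C)(C)[Si](C)(C)NCCc1ccccc1F | intermediate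
4 | 1,2-dibromotetrachloroethane | BrC(Cl)(Cl)C(Cl)(Cl)Br | starting material
5 | lithium N-(tert-butyldimethylsilyl)-N-[2-(2-fluoro-3-lithiophenyl)ethyl]amide (formed in the flask) | [Li]N(CCc1cccc([Li])c1F)[Si](C)(C)C(C)(C)C | intermediate
6 | lithium N-(tert-butyldimethylsilyl)-N-[2-(2,3-didehydrophenyl)ethyl]amide, the aryne (formed in the flask) | [Li]N(CCC1=CC=CC#C1)[Si](C)(C)C(C)(C)C | intermediate
7 | 1-(tert-butyldimethylsilyl)-7-lithioindoline (formed in the flask) | [Li]c1cccc2CCN(c12)[Si](C)(C)C(C)(C)C | intermediate
8 | 7-bromo-1-(tert-butyldimethylsilyl)indoline (formed in the flask) | CC(C)(C)[Si](C)(C)N1CCc2cccc(Br)c21 | intermediate
9 | 7-bromoindoline (7-bromo-2,3-dihydro-1H-indole) | Brc1cccc2CCNc12 | intermediate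
10 | 7-bromo-1H-indole | Brc1cccc2cc[nH]c12 | intermediate
11 | N-bromosuccinimide | O=C1CCC(=O)N1Br | starting material
12 | 3,7-dibromo-1H-indole (formed in the flask) | Brc1c[nH]c2c(Br)cccc12 | intermediate
13 | 2,3,7-tribromo-1H-indole | Brc1[nH]c2c(Br)cccc2c1Br | target

## Step count and least certain steps

Total step count: 4. Longest linear sequence: 4 steps (1 to 3 to 9 to 10 to 13).

Step 2 (key step). The most likely failure is loss of the C7 carbanion before the bromine source arrives. This could happen by proton abstraction during the warm period needed to expel LiF, or by migration of the silyl group from N1 to C7. A second risk is intermolecular addition of t-BuLi or of 7 to the aryne when concentration or base excess is too high. Fallback, which separates ring closure from the functionalisation of C7: from 3 the same base-induced closure is run but quenched with 1 M HCl/MeOH instead of 4. Protonation of 7 should give 1-(tert-butyldimethylsilyl)indoline F1, which is hydrolysed in the same work-up to indoline F2. Boc2O converts this into tert-butyl indoline-1-carboxylate F3. Carbamate-directed ortho-lithiation with s-BuLi/TMEDA in Et2O at –78 °C should give tert-butyl 7-lithioindoline-1-carboxylate F4, which is brominated with 4 to tert-butyl 7-bromoindoline-1-carboxylate F5. CF3CO2H in CH2Cl2 removes the carbamate, and the route is rejoined at 9.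

Step 4. The most likely failures are a third bromination on the benzene ring, hydrolytic diversion of the 3-bromo-3H-indole stage towards oxindoles, and decomposition of the product on acidic silica. The cause is that bromination at C2 is slower than at C3 and the product is sensitive to acid and light. Fallback, which makes the C2–Br bond by deprotonation instead of electrophilic substitution: from 10, Boc2O/DMAP should give tert-butyl 7-bromo-1H-indole-1-carboxylate F6. LiN(i-Pr)2 in THF at –78 °C removes the C2 proton without bromine–lithium exchange to give tert-butyl 7-bromo-2-lithio-1H-indole-1-carboxylate F7, which is brominated with 4 to tert-butyl 2,7-dibromo-1H-indole-1-carboxylate F8. K2CO3 in MeOH cleaves the carbamate to 2,7-dibromo-1H-indole F9, and one equivalent of 11 then brominates C3, so that the route is rejoined at 13.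

Step 3. The most likely failures are incomplete dehydrogenation and loss of material by adsorption or over-oxidation on the large excess of MnO2, whose activity varies from batch to batch. Fallback, an N-halogenation/elimination sequence in place of a surface oxidation: from 9, trichloroisocyanuric acid and DBU in CH2Cl2 at 0 °C should chlorinate nitrogen to 7-bromo-1-chloroindoline F10. Base-induced loss of hydrogen chloride then gives 7-bromo-3H-indole F11, which tautomerises, and the route is rejoined at 10.

Step 1. The most likely failures are hydrolytic cleavage of the N–Si bond during isolation and incomplete silylation; either would leave N–H groups that quench 7 in the next step. Fallback, a deprotonative silylation in the flask of the key step: from 1, n-BuLi (one equivalent) in THF at –78 °C gives lithium [2-(2-fluorophenyl)ethyl]amide F12, which is silylated by 2. The resulting solution is treated directly with t-BuLi as in step 2, so that the route is rejoined at 3 without isolation.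

## Further compounds

F1 | step 2 | 1-(tert-butyldimethylsilyl)indoline | CC(C)(C)[Si](C)(C)N1CCc2ccccc21
F2 | step 2 | indoline (2,3-dihydro-1H-indole) | C1Cc2ccccc2N1
F3 | step 2 | tert-butyl indoline-1-carboxylate | CC(C)(C)OC(=O)N1CCc2ccccc21
F4 | step 2 | tert-butyl 7-lithioindoline-1-carboxylate | [Li]c1cccc2CCN(C(=O)OC(C)(C)C)c12
F5 | step 2 | tert-butyl 7-bromoindoline-1-carboxylate | CC(C)(C)OC(=O)N1CCc2cccc(Br)c21
F6 | step 4 | tert-butyl 7-bromo-1H-indole-1-carboxylate | CC(C)(C)OC(=O)n1ccc2cccc(Br)c21
F7 | step 4 | tert-butyl 7-bromo-2-lithio-1H-indole-1-carboxylate | [Li]c1cc2cccc(Br)c2n1C(=O)OC(C)(C)C
F8 | step 4 | tert-butyl 2,7-dibromo-1H-indole-1-carboxylate | CC(C)(C)OC(=O)n1c(Br)cc2cccc(Br)c21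
F9 | step 4 | 2,7-dibromo-1H-indole | Brc1cc2cccc(Br)c2[nH]1
F10 | step 3 | 7-bromo-1-chloroindoline | ClN1CCc2cccc(Br)c21
F11 | step 3 | 7-bromo-3H-indole | Brc1cccc2CC=Nc12
F12 | step 1 | lithium [2-(2-fluorophenyl)ethyl]amide | [Li]NCCc1ccccc1F
A1 | alternative 1 | tert-butyl 3-bromo-4-[(1Z)-4,4-dibromobuta-1,3-dien-1-yl]-1H-pyrrole-1-carboxylate | CC(C)(C)OC(=O)n1cc(Br)c(/C=C\C=C(Br)Br)c1
A2 | alternative 1 | tert-butyl 3,7-dibromo-1H-indole-1-carboxylate | CC(C)(C)OC(=O)n1cc(Br)c2cccc(Br)c12
A3 | alternative 2 | N-(but-3-yn-1-yl)-4-methyl-N-[(trimethylsilyl)ethynyl]benzenesulfonamide | Cc1ccc(cc1)S(=O)(=O)N(CCC#C)C#C[Si](C)(C)C
A4 | alternative 2 | acetylene | C#C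
A5 | alternative 2 | 1-(4-methylbenzenesulfonyl)-7-(trimethylsilyl)indoline | Cc1ccc(cc1)S(=O)(=O)N1CCc2cccc([Si](C)(C)C)c21
A6 | alternative 2 | 7-bromo-1-(4-methylbenzenesulfonyl)indoline | Cc1ccc(cc1)S(=O)(=O)N1CCc2cccc(Br)c21
A7 | alternative 3 | 2-bromoaniline | Nc1ccccc1Br
A8 | alternative 3 | ethyl propiolate | CCOC(=O)C#C
A9 | alternative 3 | ethyl (2Z)-3-[(2-bromophenyl)amino]prop-2-enoate | CCOC(=O)/C=C\Nc1ccccc1Br
A10 | alternative 3 | ethyl 7-bromo-1H-indole-3-carboxylate | CCOC(=O)c1c[nH]c2c(Br)cccc12
A11 | alternative 3 | 7-bromo-1H-indole-3-carboxylic acid | OC(=O)c1c[nH]c2c(Br)cccc12
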